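**Plan**
- Retrosynthesis: the pyrrole is the sulfinic-acid-elimination product of an N-tosyl 2,5-dihydropyrrole-2-carboxylate. Its ring C3=C4 bond is cut by ring-closing metathesis, then N1–C5 (allyl donor), then C2–C3 (alkenyl Grignard reagent plus N-tosyl iminoacetate), then the side-chain C1'–C2' bond (C20 Grignard reagent plus 2,3-dibromopropene).
- Enabling feature: ring bond C3–C4 joins the henicosyl-bearing C3 to an unsubstituted C4–H, next to the ester-bearing C2 and N1. C3 can therefore be the substituted carbon of a 1,1-disubstituted alkene on a glycine α-carbon (C2), C4/C5 can come from an N-allyl group, and the only ring of the target is the one metathesis closes.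
- Forward order: chain assembly (C20 + C3), C2–C3 bond, N-allylation, closure of the single five-membered ring at C3=C4, aromatisation.
- Stereochemistry: the target has no stereocentre; the C2 centre of the intermediates is made racemic and is erased in the last step.

Key step: step 5

Remark: methyl glyoxylate is taken as the freshly distilled monomer, and every intermediate with a stereocentre at C2 is a racemate.

**Route**

Step 1
Reactants: 1 1-bromoicosane; 2 2,3-dibromopropene
Product: 4 2-bromotricos-1-ene, via icosylmagnesium bromide 3 (not isolated)
Conditions: Mg, THF, 50 °C; then add to 2 (1.2 equiv), CuI (5 mol %), THF, 0 °C to rt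
Reagents that add atoms: none
Why: Grignard formation followed by copper-catalysed allylic substitution on 2,3-dibromopropene (SN2 and SN2' attack give the same product) is a standard way to 2-bromo-1-alkenes, the vinylic C–Br bond being inert under these conditions.

Step 2
Reactants: 5 methyl glyoxylate; 6 p-toluenesulfonyl isocyanate
Product: 7 methyl (E)-2-(tosylimino)acetate
Conditions: toluene, 110 °C (CO2 evolution); concentrate, use crude under Ar
Reagents that add atoms: none
Why: Aza-Wittig-type exchange of the aldehyde C=O with the isocyanate N=C through a [2+2]/retro-[2+2] sequence that releases CO2 is the established preparation of N-sulfonyl iminoacetates.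

Step 3
Reactants: 4 2-bromotricos-1-ene; 7 methyl (E)-2-(tosylimino)acetate
Product: 9 methyl 3-methylidene-2-(tosylamino)tetracosanoate (racemic), via tricos-1-en-2-ylmagnesium bromide 8 (not isolated)
Conditions: 4, Mg turnings (cat. I2), THF, 65 °C; then add to 7 (1.3 equiv), THF, −78 °C; H2O quench
Reagents that add atoms: none
Why: Magnesium insertion into the 2-bromo-1-alkene and 1,2-addition of the alkenyl Grignard reagent to the strongly electrophilic N-sulfonyl α-imino ester (Grignard addition to an electrophilic glycine equivalent) should outpace attack on the methyl ester at −78 °C and gives the C2 centre as a racemate because no chiral element is present.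

Step 4
Reactants: 9 methyl 3-methylidene-2-(tosylamino)tetracosanoate (racemic); 10 prop-2-en-1-ol (allyl alcohol)
Product: 11 methyl 3-methylidene-2-[prop-2-enyl(tosyl)amino]tetracosanoate (racemic)
Conditions: PPh3, DIAD, THF, 0 °C to rt
Reagents that add atoms: none
Why: Mitsunobu N-alkylation of the acidic N-tosyl α-amino ester with a primary allylic alcohol runs without added carbonate or alkoxide base, so the β,γ-alkene should stay out of conjugation with the ester.

Step 5
Reactants: 11 methyl 3-methylidene-2-[prop-2-enyl(tosyl)amino]tetracosanoate (racemic)
Product: 12 methyl 3-henicosyl-1-tosyl-2,5-dihydro-1H-pyrrole-2-carboxylate (racemic)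
Conditions: second-generation Grubbs catalyst RuCl2(=CHPh)(PCy3)(H2IMes) (5 mol %), 1,4-benzoquinone (10 mol %), toluene (0.01 M), 70 °C, Ar sparge
Reagents that add atoms: none
Why: Olefin metathesis by the metallacyclobutane mechanism: RuCl2(=CHPh)(PCy3)(H2IMes) sheds PCy3, exchanges its benzylidene for the unhindered N-allyl terminus, and the new alkylidene adds across the 1,1-disubstituted alkene to a ruthenacyclobutane whose cycloreversion gives the C3=C4 bond and a ruthenium methylidene, with ethylene leaving the solution. The closest known reaction type is ring-closing metathesis of N-allyl-N-(2-substituted allyl) sulfonamides to 3-substituted N-sulfonyl 2,5-dihydropyrroles with this catalyst class. The single ring formed is the five-membered 2,5-dihydropyrrole, closed as the ring-closing metathesis of a 4-aza-1,6-diene in which the new trisubstituted double bond ends up endocyclic. No stereocentre is created and the racemic C2 centre is a spectator. The step needs ring closure to beat intermolecular cross-metathesis of the allyl ends and must leave the β,γ-alkene out of conjugation with the ester; the five-membered tether, the N-sulfonyl group (no basic amine to bind ruthenium), the 0.01 M dilution and base-free conditions with 1,4-benzoquinone as hydride scavenger are expected to secure both.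

Step 6
Reactants: 12 methyl 3-henicosyl-1-tosyl-2,5-dihydro-1H-pyrrole-2-carboxylate (racemic)
Product: 14 methyl 3-henicosyl-1H-pyrrole-2-carboxylate (target), via methyl 4-henicosyl-2H-pyrrole-5-carboxylate 13 (not isolated)
Conditions: DBU (3 equiv), THF–DMF, 60 °C
Reagents that add atoms: none
Why: DBU removes the acidic C2–H (α to the ester and allylic), the anion expels p-toluenesulfinate from nitrogen in an E1cB elimination to the 2H-pyrrole, and a proton shift from the ring CH2 to nitrogen gives the aromatic pyrrole, a known base-induced aromatisation of N-sulfonyl 3-pyrrolines.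

**Compound list**

1 | 1-bromoicosane | CCCCCCCCCCCCCCCCCCCCBr | starting material
2 | 2,3-dibromopropene | BrCC(Br)=C | starting material
3 | icosylmagnesium bromide | CCCCCCCCCCCCCCCCCCCC[Mg]Br | intermediate (not isolated)
4 | 2-bromotricos-1-ene | CCCCCCCCCCCCCCCCCCCCCC(Br)=C | intermediate
5 | methyl glyoxylate | COC(=O)C=O | starting material
6 | p-toluenesulfonyl isocyanate | Cc1ccc(cc1)S(=O)(=O)N=C=O | starting material
7 | methyl (E)-2-(tosylimino)acetate | COC(=O)/C=N/S(=O)(=O)c1ccc(C)cc1 | intermediate
8 | tricos-1-en-2-ylmagnesium bromide | CCCCCCCCCCCCCCCCCCCCCC(=C)[Mg]Br | intermediate (not isolated)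
9 | methyl 3-methylidene-2-(tosylamino)tetracosanoate (racemic) | CCCCCCCCCCCCCCCCCCCCCC(=C)C(NS(=O)(=O)c1ccc(C)cc1)C(=O)OC | intermediate
10 | prop-2-en-1-ol (allyl alcohol) | C=CCO | starting material
11 | methyl 3-methylidene-2-[prop-2-enyl(tosyl)amino]tetracosanoate (racemic) | CCCCCCCCCCCCCCCCCCCCCC(=C)C(C(=O)OC)N(CC=C)S(=O)(=O)c1ccc(C)cc1 | intermediate
12 | methyl 3-henicosyl-1-tosyl-2,5-dihydro-1H-pyrrole-2-carboxylate (racemic) | CCCCCCCCCCCCCCCCCCCCCC1=CCN(S(=O)(=O)c2ccc(C)cc2)C1C(=O)OC | intermediate
13 | methyl 4-henicosyl-2H-pyrrole-5-carboxylate | CCCCCCCCCCCCCCCCCCCCCC1=CCN=C1C(=O)OC | intermediate (not isolated)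
14 | methyl 3-henicosyl-1H-pyrrole-2-carboxylate | CCCCCCCCCCCCCCCCCCCCCc1cc[nH]c1C(=O)OC | target

**Step count**

Total step count: 6.
Longest linear sequence: 5 steps (steps 1, 3, 4, 5, 6 from 1-bromoicosane); step 2 is a one-step side branch.

**Steps most likely to fail**

1. Step 3. Magnesium insertion into the long-chain 2-bromoalkene may be sluggish and accompanied by homocoupling. The alkenylmagnesium reagent may also attack the ester carbonyl or the imine nitrogen, and the imine may oligomerise before it is trapped. Fallback, from 4 back to 11: bromine–lithium exchange on 4 with tert-butyllithium (2 equiv, THF, −78 °C), trapping with B(OiPr)3 and acidic hydrolysis should give tricos-1-en-2-ylboronic acid F1. A Petasis borono-Mannich three-component reaction of this boronic acid with prop-2-en-1-amine and glyoxylic acid monohydrate (CH2Cl2, rt) should give racemic 3-methylidene-2-(prop-2-enylamino)tetracosanoic acid F2. Esterification with Me3SiCHN2 in MeOH–toluene should give methyl 3-methylidene-2-(prop-2-enylamino)tetracosanoate F3. N-Sulfonylation with p-toluenesulfonyl chloride, pyridine and cat. DMAP in CH2Cl2 rejoins the route at 11. No strongly basic organometallic meets an ester in this sequence, and steps 2 to 4 are bypassed.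

2. Step 5. Closure onto the hindered 1,1-disubstituted alkene may be slow, which would let intermolecular cross-metathesis of the allyl ends and ruthenium-hydride-induced double-bond migration take over. Fallback, from 4 to 14: dehydrobromination of 4 with NaNH2 (3 equiv, THF, 60 °C, aqueous quench) should give tricos-1-yne F4. An Ag2CO3-catalysed formal [3+2] cycloaddition of this alkyne with methyl isocyanoacetate (1,4-dioxane, 80 °C) places the ester on C2 and the chain on C3 and gives the target 14 directly. This builds the pyrrole without any metathesis.

3. Step 4. Alkylation at the congested sulfonamide nitrogen may be incomplete, and the basic Mitsunobu betaine may pull the β,γ-alkene into conjugation with the ester. Fallback, from 9 back to 11: Tsuji–Trost N-allylation of 9 with allyl methyl carbonate and Pd(PPh3)4 (a zerovalent palladium complex) in THF at rt. The sulfonamide attacks a π-allylpalladium electrophile under neutral conditions, the only base being the methoxide released on ionisation, and the product is 11. No new compound arises (F0).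

**Further compounds**

F1 | step 3 | tricos-1-en-2-ylboronic acid | CCCCCCCCCCCCCCCCCCCCCC(=C)B(O)O
F2 | step 3 | 3-methylidene-2-(prop-2-enylamino)tetracosanoic acid (racemic) | CCCCCCCCCCCCCCCCCCCCCC(=C)C(NCC=C)C(=O)O
F3 | step 3 | methyl 3-methylidene-2-(prop-2-enylamino)tetracosanoate (racemic) | CCCCCCCCCCCCCCCCCCCCCC(=C)C(NCC=C)C(=O)OC
F4 | step 5 | tricos-1-yne | CCCCCCCCCCCCCCCCCCCCCC#C
F0 | step 4 | none | none
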